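**Retrosynthetic overview**

1. Ring B of the target (C1' O-aryl, C2' OH, C3' H, C4'/C5'/C6' Br) has its middle bromine C5' para to the C2' oxygen and flanked by C4' and C6'. So 14 ⇐ benzyl ether 13 (O–Bn cleavage) ⇐ aniline 10, whose C5' NH2 sends bromine to C4' and C6' and is then itself exchanged for bromine.
2. 10 ⇐ nitro ether 9 ⇐ phenol 8 (O-methylation). The ring A bromines (C3 and C5, ortho and para to the C2 oxygen) come from dibromination of the free phenol 7.
3. 7 ⇐ aldehyde 5 (Dakin oxidation) ⇐ 2-(benzyloxy)-5-nitrophenol 3 + 2-fluorobenzaldehyde 4 (SNAr forms the diaryl ether C–O bond); 3 ⇐ 4-nitrocatechol 1 + benzyl bromide 2.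
4. No ring is formed: ring B is bought as 1 and ring A as 4.

Key step: step 7

Assumption: the target has no stereocentre, so no stereodescriptors are needed. Ring A is the methoxy-bearing ring (C1 O-aryl, C2 OMe, C3 Br, C5 Br) and ring B the phenol ring (C1'–C6').

**Route**

Step 1
Reactants: 1 4-nitrocatechol; 2 benzyl bromide
Product: 3 2-(benzyloxy)-5-nitrophenol
Conditions: BnBr (1.0 equiv), K2CO3 (1.0 equiv), DMF, rt
Reagents that add atoms: none
Why: Williamson ether synthesis: one equivalent of base deprotonates only the more acidic hydroxyl para to the nitro group, and this mono-phenoxide is benzylated, which leaves the free hydroxyl meta to nitro.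

Step 2
Reactants: 3 2-(benzyloxy)-5-nitrophenol; 4 2-fluorobenzaldehyde
Product: 5 2-[2-(benzyloxy)-5-nitrophenoxy]benzaldehyde
Conditions: K2CO3 (1.5 equiv), DMF, 110 °C
Reagents that add atoms: none
Why: Nucleophilic aromatic substitution (SNAr): the phenoxide of 3 adds to the C–F carbon of 4, the Meisenheimer adduct is stabilised by the ortho formyl group, and loss of fluoride forms the diaryl ether C–O bond.

Step 3
Reactants: 5 2-[2-(benzyloxy)-5-nitrophenoxy]benzaldehyde
Product: 7 2-[2-(benzyloxy)-5-nitrophenoxy]phenol, via aryl formate 6 (not isolated)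
Conditions: mCPBA (1.5 equiv), CH2Cl2, rt; then 2 M NaOH, MeOH, 0 °C; HCl work-up
Reagents that add atoms: 3-chloroperbenzoic acid (mCPBA), OOC(=O)c1cccc(Cl)c1
Why: Dakin-type Baeyer–Villiger oxidation: the aryl group, made migration-prone by its ortho oxygen substituent, shifts to oxygen in the Criegee adduct to give formate 6, which hydroxide saponifies to the phenol while the nitro group and the benzyl ether are inert to peracid and cold base.

Step 4
Reactants: 7 2-[2-(benzyloxy)-5-nitrophenoxy]phenol
Product: 8 2-[2-(benzyloxy)-5-nitrophenoxy]-4,6-dibromophenol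
Conditions: Br2 (2.05 equiv), NaOAc (2.2 equiv), AcOH, 15 °C to rt
Reagents that add atoms: bromine, BrBr
Why: Electrophilic aromatic bromination: the free hydroxyl makes its own ring by far the most reactive and directs bromine to its para and its one free ortho carbon (later C5 and C3 of ring A), while the nitro-deactivated ring B and the benzyl ring do not compete and NaOAc buffers the HBr.

Step 5
Reactants: 8 2-[2-(benzyloxy)-5-nitrophenoxy]-4,6-dibromophenol
Product: 9 1-(benzyloxy)-2-(3,5-dibromo-2-methoxyphenoxy)-4-nitrobenzene
Conditions: MeI (1.5 equiv), K2CO3 (1.5 equiv), DMF, rt to 40 °C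
Reagents that add atoms: iodomethane, CI
Why: Williamson O-methylation: the acidic, doubly ortho-substituted dibromophenoxide is alkylated by the unhindered electrophile iodomethane, and no other nucleophilic site is present.

Step 6
Reactants: 9 1-(benzyloxy)-2-(3,5-dibromo-2-methoxyphenoxy)-4-nitrobenzene
Product: 10 4-(benzyloxy)-3-(3,5-dibromo-2-methoxyphenoxy)aniline
Conditions: Fe powder (5 equiv), NH4Cl, EtOH/H2O 4:1, 80 °C
Reagents that add atoms: none
Why: Béchamp-type dissolving-metal reduction of the nitro group by electron transfer from iron, chosen because it leaves the aryl C–Br bonds and the benzyl ether intact where catalytic hydrogenation would not.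

Step 7
Reactants: 10 4-(benzyloxy)-3-(3,5-dibromo-2-methoxyphenoxy)aniline
Product: 13 1-(benzyloxy)-3,4,5-tribromo-2-(3,5-dibromo-2-methoxyphenoxy)benzene, via dibromoaniline 11 (not isolated), via diazonium bromide 12 (not isolated)
Conditions: NBS (2.05 equiv), MeCN, 0 °C, dark; then CuBr2 (1.5 equiv), t-BuONO (1.5 equiv), 0 to 60 °C
Reagents that add atoms: N-bromosuccinimide, O=C1CCC(=O)N1Br; copper dibromide CuBr2, Br[Cu]Br
Why: N-Bromosuccinimide brominates the aniline by electrophilic aromatic substitution at C4' and C6', the two carbons ortho to nitrogen, because the para carbon C2' carries the benzyloxy group, C3' is meta to nitrogen, and the only methoxy-activated positions of ring A already hold bromine. tert-Butyl nitrite then nitrosates the weakly basic 2,6-dibromoaniline 11 to the diazonium ion 12, which is reduced by monovalent copper formed in the flask to an aryl radical with loss of N2, and this radical takes a bromine atom from CuBr2 to form the C5'–Br bond. The closest known reaction types are the ortho,ortho-dibromination of para-substituted anilines and the non-aqueous Sandmeyer bromodediazoniation with an alkyl nitrite and CuBr2. No ring is closed and no stereocentre is formed. The step needs exactly two brominations, both ortho to nitrogen, and clean substitution of a diazonium group flanked by two bromines; the first is secured by the strength of the amino director, the blocked para position and two equivalents of reagent at 0 °C in the dark, the second by the anhydrous medium and the excess of CuBr2, which outrun hydrogen abstraction and phenol formation. The radical centre at C5' is para to the benzyloxy group and meta to the aryloxy group, so neither a 1,5-hydrogen shift from the benzylic CH2 nor a Pschorr-type attack on ring A is geometrically open.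

Step 8
Reactants: 13 1-(benzyloxy)-3,4,5-tribromo-2-(3,5-dibromo-2-methoxyphenoxy)benzene
Product: 14 3,4,5-tribromo-2-(3,5-dibromo-2-methoxyphenoxy)phenol
Conditions: BCl3 (2 equiv), pentamethylbenzene (3 equiv), CH2Cl2, −78 °C; MeOH quench
Reagents that add atoms: none
Why: Lewis-acid debenzylation: BCl3 coordinates the benzylic ether oxygen, the benzyl cation is captured by pentamethylbenzene in a Friedel–Crafts alkylation so it cannot re-alkylate the bromophenol, and at −78 °C the hindered aryl methyl ether, the diaryl ether and the C–Br bonds are untouched.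

**Compound list**

1 | 4-nitrocatechol | Oc1ccc(cc1O)[N+](=O)[O-] | starting material
2 | benzyl bromide | BrCc1ccccc1 | starting material
3 | 2-(benzyloxy)-5-nitrophenol | Oc1cc([N+](=O)[O-])ccc1OCc1ccccc1 | intermediate
4 | 2-fluorobenzaldehyde | O=Cc1ccccc1F | starting material
5 | 2-[2-(benzyloxy)-5-nitrophenoxy]benzaldehyde | O=Cc1ccccc1Oc1cc([N+](=O)[O-])ccc1OCc1ccccc1 | intermediate
6 | 2-[2-(benzyloxy)-5-nitrophenoxy]phenyl formate | O=COc1ccccc1Oc1cc([N+](=O)[O-])ccc1OCc1ccccc1 | intermediate
7 | 2-[2-(benzyloxy)-5-nitrophenoxy]phenol | Oc1ccccc1Oc1cc([N+](=O)[O-])ccc1OCc1ccccc1 | intermediate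
8 | 2-[2-(benzyloxy)-5-nitrophenoxy]-4,6-dibromophenol | Oc1c(Br)cc(Br)cc1Oc1cc([N+](=O)[O-])ccc1OCc1ccccc1 | intermediate
9 | 1-(benzyloxy)-2-(3,5-dibromo-2-methoxyphenoxy)-4-nitrobenzene | COc1c(Br)cc(Br)cc1Oc1cc([N+](=O)[O-])ccc1OCc1ccccc1 | intermediate
10 | 4-(benzyloxy)-3-(3,5-dibromo-2-methoxyphenoxy)aniline | COc1c(Br)cc(Br)cc1Oc1cc(N)ccc1OCc1ccccc1 | intermediate
11 | 4-(benzyloxy)-2,6-dibromo-3-(3,5-dibromo-2-methoxyphenoxy)aniline | COc1c(Br)cc(Br)cc1Oc1c(Br)c(N)c(Br)cc1OCc1ccccc1 | intermediate
12 | 4-(benzyloxy)-2,6-dibromo-3-(3,5-dibromo-2-methoxyphenoxy)benzenediazonium bromide | COc1c(Br)cc(Br)cc1Oc1c(Br)c([N+]#N)c(Br)cc1OCc1ccccc1.[Br-] | intermediate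
13 | 1-(benzyloxy)-3,4,5-tribromo-2-(3,5-dibromo-2-methoxyphenoxy)benzene | COc1c(Br)cc(Br)cc1Oc1c(OCc2ccccc2)cc(Br)c(Br)c1Br | intermediate
14 | 3,4,5-tribromo-2-(3,5-dibromo-2-methoxyphenoxy)phenol | COc1c(Br)cc(Br)cc1Oc1c(O)cc(Br)c(Br)c1Br | target

**Step count**

Total steps: 8. Longest linear sequence: 8 steps, from 4-nitrocatechol 1 to 14.

**Steps most likely to fail**

Step 7. Bromination may run past two bromines (at C3' or at the benzylic CH2) or oxidise the electron-rich aniline. In the one-flask medium, which still holds succinimide and tert-butanol, the hindered diazonium ion may be diverted to hydrogen abstraction (C5'–H) or to phenol and azo products. The fallback separates the operations and sets out from 10. Bromination with benzyltrimethylammonium tribromide (2.0 equiv) and CaCO3 in CH2Cl2/MeOH at rt should give 11, which is isolated and purified. Diazotisation with t-BuONO and BF3·OEt2 in THF at −15 °C and precipitation with Et2O should give the salt 4-(benzyloxy)-2,6-dibromo-3-(3,5-dibromo-2-methoxyphenoxy)benzenediazonium tetrafluoroborate F1. This salt is treated with KBr and catalytic CuBr/CuBr2/1,10-phenanthroline in MeCN at rt, and the route is rejoined at 13.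

Step 3. Hydride instead of aryl migration in the Criegee adduct would give the benzoic acid, because the nitro-substituted aryloxy group is only a weak donor. The fallback avoids the aldehyde altogether and sets out from 3. Alkylation with 2-chlorocyclohexanone (K2CO3, catalytic KI, DMF, 60 °C) should give racemic 2-[2-(benzyloxy)-5-nitrophenoxy]cyclohexan-1-one F2. Aerobic dehydrogenation of the cyclohexanone to the phenol with Pd(OCOCF3)2 (5 mol %), 2-(dimethylamino)pyridine, TsOH and O2 in DMSO at 80 °C rejoins the route at 7. As this path bypasses step 2 as well, it also covers a sluggish SNAr reaction or benzyl transfer at 110 °C.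

Step 1. Alkylation may occur in part at the hydroxyl meta to nitro or at both oxygens, which would give a mixture of regioisomers and the dibenzyl ether. The fallback fixes the position of the free hydroxyl through a nitrogen substituent and sets out from benzyl bromide 2. Commercial 2-amino-4-nitrophenol is O-benzylated at its acidic hydroxyl (K2CO3, DMF, rt) to give 2-(benzyloxy)-5-nitroaniline F3. Diazotisation (NaNO2, aqueous H2SO4, 0 °C) and hydroxydediazoniation with Cu2O and Cu(NO3)2 in water at rt rejoin the route at 3.

**Further compounds**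

F1 | step 7 | 4-(benzyloxy)-2,6-dibromo-3-(3,5-dibromo-2-methoxyphenoxy)benzenediazonium tetrafluoroborate | COc1c(Br)cc(Br)cc1Oc1c(Br)c([N+]#N)c(Br)cc1OCc1ccccc1.F[B-](F)(F)F
F2 | step 3 | 2-[2-(benzyloxy)-5-nitrophenoxy]cyclohexan-1-one (racemic) | O=C1CCCCC1Oc1cc([N+](=O)[O-])ccc1OCc1ccccc1
F3 | step 1 | 2-(benzyloxy)-5-nitroaniline | Nc1cc([N+](=O)[O-])ccc1OCc1ccccc1
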